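**Retrosynthetic overview**
1. 42 ⇐ lactone 36 by desilylation, site-selective acylation of O4 with acid 39, acetylation of O9/O14 and removal of the PMB group on O16.
2. Key disconnection C7–C8: 36 ⇐ monocyclic seco keto aldehyde 34 by a SmI2 pinacol macrocyclisation followed in the same flask by lactonisation. Ring order: ring A (from carvone) first, then the ten-membered carbocycle C1–C10, then the γ-lactone (C7, C8, C17, C19, O).
3. Enabling feature: C7–C8, the bond shared by the ten-membered ring and the γ-lactone, is a vicinal diol bond (lactone oxygen on C7, tertiary OH on C8), and C8 is β to the lactone carbonyl C19. The precursor is therefore a C7 enal plus a C8 ketone that is part of a β-keto ester (C8–C17–C19), which chelates samarium and then acylates O7.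
4. 34 ⇐ ring A aldehyde 17 + (Z)-enone 24: boron aldol (C2–C3), Evans–Tishchenko reduction (C4 and the O2 acetate), Masamune–Brooks homologation of the C8 acid (C17–C19).
5. 17 ⇐ (S)-carvone 1 (C1 by two α′-alkylations, O14 by Criegee rearrangement, C10/C9 by epoxidation, Wharton transposition and [2,3]-Wittig rearrangement); 24 ⇐ but-2-yne-1,4-diol 18.

Key step: step 23

Remark: briarane numbering of 42 is used for every compound (ring A = C1, C10–C14; C15 on C1, C16 on C5, C18 on C17, C20 on C11; carvone C1–C6 become C10, C11, C12, C13, C14, C1). β is the ring A face carrying C15 in 42, α the face of the C14 oxygen. C17 of the β-keto esters 32–34 is stereolabile and is drawn without configuration.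

**Route**

Step 1
Reactants: 1 (S)-(+)-carvone
Product: 3 1β-(dimethoxymethyl) enone (acetal trans to the isopropenyl group), via silyl dienol ether 2 (not isolated)
Conditions: LiN(i-Pr)2, TMSCl, THF, −78 °C; solvent exchange to CH2Cl2; HC(OMe)3, TMSOTf (5 mol%), −78 °C
Reagents that add atoms: trimethyl orthoformate (COC(OC)OC)
Why: Kinetic α′-enolisation/silylation gives the cross-conjugated silyl dienol ether, and its Mukaiyama-type addition to the dimethoxycarbenium ion installs the masked C2 aldehyde anti to the isopropenyl group (this centre is re-set in step 2).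

Step 2
Reactants: 3 1β-(dimethoxymethyl) enone
Product: 5 1α-(dimethoxymethyl)-1β-methyl enone, via potassium enolate 4 (not isolated)
Conditions: KN(SiMe3)2, THF, −78 °C; MeI, −78 → −20 °C
Reagents that add atoms: iodomethane (CI)
Why: Enolate C-alkylation: A(1,2) strain holds the C14 isopropenyl group pseudoaxial, so iodomethane should enter the planar C1 enolate from the opposite face, setting the quaternary C1 with methyl trans to the C14 substituent.

Step 3
Reactants: 5 1α-(dimethoxymethyl)-1β-methyl enone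
Product: 8 14α-acetate, via methoxy hydroperoxide 6 (not isolated), via peroxyacetate 7 (not isolated)
Conditions: O3, CH2Cl2/MeOH, −78 °C; then Ac2O, Et3N, DMAP (cat.), 0 → 40 °C
Reagents that add atoms: ozone ([O-][O+]=O); methanol (CO)
Why: Criegee rearrangement: ozone should cleave only the electron-rich isopropenyl group (not the enone), and the 1,2-shift of C14 from carbon to oxygen in the peroxyacetate proceeds with retention, giving the 14α-acetate.

Step 4
Reactants: 8 14α-acetate
Product: 9 14α-alcohol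
Conditions: K2CO3, MeOH, 0 °C
Reagents that add atoms: none
Why: Mild transesterification removes the acetate without touching a stereocentre; the quaternary C1 blocks β-elimination.

Step 5
Reactants: 9 14α-alcohol
Product: 10 14α-silyl ether
Conditions: TBSOTf, 2,6-lutidine, CH2Cl2, −78 °C
Reagents that add atoms: tert-butyldimethylsilyl triflate (CC(C)(C)[Si](C)(C)OS(=O)(=O)C(F)(F)F)
Why: Silylation of the hindered secondary alcohol gives a group that survives base, hydrazine and enolate chemistry.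

Step 6
Reactants: 10 14α-silyl ether
Product: 11 11β,12β-epoxy ketone
Conditions: 30% H2O2, NaOH (cat.), MeOH, 0 °C
Reagents that add atoms: hydrogen peroxide (OO)
Why: Weitz–Scheffer nucleophilic epoxidation: hydroperoxide should add axially to C12 anti to the C14 substituent, as in carvone, giving the β-epoxide.

Step 7
Reactants: 11 11β,12β-epoxy ketone
Product: 12 12β-allylic alcohol (C10=C11)
Conditions: N2H4·H2O, AcOH (cat.), MeOH, 0 → 40 °C
Reagents that add atoms: none
Why: Wharton transposition: the epoxy hydrazone fragments with loss of N2 to the transposed allylic alcohol, and the C12–O bond (β) is not broken.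

Step 8
Reactants: 12 12β-allylic alcohol
Product: 13 tert-butyl (12β-allyloxy)acetate
Conditions: BrCH2CO2t-Bu, 50% aq. NaOH, n-Bu4NHSO4 (cat.), toluene, 0 °C → rt
Reagents that add atoms: tert-butyl bromoacetate (CC(C)(C)OC(=O)CBr)
Why: Phase-transfer Williamson etherification; the tert-butyl ester resists hydrolysis and transesterification.

Step 9
Reactants: 13 tert-butyl (12β-allyloxy)acetate
Product: 15 (9R)-hydroxy tert-butyl ester (C11=C12), via lithium enolate 14 (not isolated)
Conditions: LiN(i-Pr)2, THF, −78 → −20 °C; aq. NH4Cl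
Reagents that add atoms: none
Why: Ester-enolate [2,3]-Wittig rearrangement: the envelope transition state transfers the C12–O bond suprafacially into a C10–C9 bond on the β face, and the ester on the carbanion carbon should sit away from the quaternary C1, giving 10α-H and (9R).

Step 10
Reactants: 15 (9R)-hydroxy tert-butyl ester
Product: 16 9,14-bis(silyl ether)
Conditions: TBSOTf, 2,6-lutidine, CH2Cl2, −78 °C
Reagents that add atoms: tert-butyldimethylsilyl triflate (CC(C)(C)[Si](C)(C)OS(=O)(=O)C(F)(F)F)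
Why: Silylation at low temperature leaves the dimethyl acetal intact and gives an O9 group that is a poor leaving group in step 23.

Step 11
Reactants: 16 9,14-bis(silyl ether)
Product: 17 ring A C2 aldehyde
Conditions: PPTS, acetone/H2O (10:1), 55 °C
Reagents that add atoms: water (O)
Why: Acid-catalysed acetal hydrolysis; the aldehyde is non-enolisable and the hindered secondary silyl ethers and the tert-butyl ester should survive.

Step 12
Reactants: 18 but-2-yne-1,4-diol
Product: 19 mono-PMB ether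
Conditions: NaH (1 equiv), PMBCl, n-Bu4NI (cat.), THF/DMF, 0 °C → rt (diol in threefold excess)
Reagents that add atoms: 4-methoxybenzyl chloride (COc1ccc(CCl)cc1)
Why: Williamson mono-etherification of the symmetric diol used in excess.

Step 13
Reactants: 19 mono-PMB ether
Product: 21 (Z)-iodoalkenol, via alkenylalanate 20 (not isolated)
Conditions: NaAlH2(OCH2CH2OMe)2, THF, 0 °C; then I2, −78 → 0 °C
Reagents that add atoms: iodine (II)
Why: Hydroxyl-directed trans-hydroalumination places aluminium on the alkyne carbon remote from the hydroxyl in a five-membered alanate, and iodinolysis with retention gives the (Z)-iodoalkene (I on C5, cis to C7).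

Step 14
Reactants: 21 (Z)-iodoalkenol
Product: 22 (Z)-iodoalkene silyl ether
Conditions: TBSCl, imidazole, DMF, rt
Reagents that add atoms: tert-butyldimethylsilyl chloride (CC(C)(C)[Si](C)(C)Cl)
Why: Silylation of the primary allylic alcohol (O7), to be freed selectively in step 21.

Step 15
Reactants: 22 (Z)-iodoalkene silyl ether
Product: 24 (Z)-enone, via ethoxydiene 23 (not isolated)
Conditions: tributyl(1-ethoxyvinyl)stannane, Pd(PPh3)4 (5 mol%), toluene, 90 °C; then 5% aq. oxalic acid, THF, rt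
Reagents that add atoms: tributyl(1-ethoxyvinyl)stannane (CCCC[Sn](CCCC)(CCCC)C(=C)OCC); water (O)
Why: Stille coupling proceeds with retention of alkene geometry, and mild hydrolysis of the enol ether unveils the methyl ketone (C3, C4) cis to C7.

Step 16
Reactants: 24 (Z)-enone; 17 ring A C2 aldehyde
Product: 26 (2R)-aldol, via boron enolate 25 (not isolated)
Conditions: 24, (−)-Ipc2BCl, Et3N, Et2O, 0 °C; then 17, −78 → −20 °C; H2O2, MeOH, pH 7 buffer, 0 °C
Reagents that add atoms: none
Why: Paterson boron aldol of a methyl ketone: the diisopinocampheylboron enolate should add under reagent control (boat-like transition state) to the Re face of the non-enolisable aldehyde, giving the (2R) alcohol.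

Step 17
Reactants: 26 (2R)-aldol
Product: 27 (2R,4R)-2-acetate 4-alcohol
Conditions: CH3CHO (6 equiv), SmI2 (0.3 equiv), THF, −10 °C
Reagents that add atoms: acetaldehyde (CC=O)
Why: Evans–Tishchenko reduction: the samarium-bound hemiacetal of O2 with acetaldehyde delivers hydride intramolecularly to C4 through a chair-like transition state, giving the 1,3-anti (4R) alcohol and leaving O2 as its acetate.

Step 18
Reactants: 27 (2R,4R)-2-acetate 4-alcohol
Product: 28 4-silyl ether
Conditions: TBSOTf, 2,6-lutidine, CH2Cl2, −78 °C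
Reagents that add atoms: tert-butyldimethylsilyl triflate (CC(C)(C)[Si](C)(C)OS(=O)(=O)C(F)(F)F)
Why: Silylation makes O4 a poor leaving group for the reductive key step.

Step 19
Reactants: 28 4-silyl ether
Product: 30 C8 carboxylic acid, via trimethylsilyl ester 29 (not isolated)
Conditions: TMSOTf, 2,6-lutidine, CH2Cl2, 0 °C → rt; then pH 7 buffer, THF
Reagents that add atoms: none
Why: Silyl triflate-mediated cleavage of the tert-butyl ester (loss of isobutene) under non-hydrolytic conditions spares the acetate and silyl ethers; the silyl ester falls apart on work-up.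

Step 20
Reactants: 30 C8 carboxylic acid
Product: 32 β-keto ester (C17 epimers), via acyl imidazolide 31 (not isolated)
Conditions: CDI, THF, rt; then KO2CCH(CH3)CO2CH3, MgCl2, Et3N, MeCN/THF, rt → 40 °C
Reagents that add atoms: potassium methyl methylmalonate (COC(=O)C(C)C(=O)[O-].[K+])
Why: Masamune–Brooks homologation: the acyl imidazolide C-acylates the magnesium enolate of the malonate half ester and decarboxylation gives the α-methyl β-keto ester under neutral conditions (C17 stereolabile).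

Step 21
Reactants: 32 β-keto ester
Product: 33 C7 allylic alcohol
Conditions: HF·pyridine, pyridine, THF, 0 °C
Reagents that add atoms: none
Why: Buffered fluoride should cleave the primary allylic silyl ether much faster than the four secondary ones.

Step 22
Reactants: 33 C7 allylic alcohol
Product: 34 seco keto aldehyde ((5Z)-enal)
Conditions: MnO2, CH2Cl2, rt
Reagents that add atoms: none
Why: MnO2 oxidises only the allylic alcohol under neutral conditions, which should preserve the (Z)-enal geometry and leave the β-keto ester untouched.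

Step 23
Reactants: 34 seco keto aldehyde
Product: 36 tricyclic lactone, via diol ester 35 (not isolated)
Conditions: SmI2 (3 equiv), THF, −78 °C → rt, 34 added over 6 h to 0.002 M; then aq. NH4Cl
Reagents that add atoms: none
Why: SmI2 transfers one electron to the C8 ketone, which is activated as a six-membered chelate of trivalent samarium with the C19 ester carbonyl; the ketyl couples with the C7 aldehyde carbon held on the same metal, a second electron gives the bis-alkoxide of 35, and the C7 alkoxide then acylates itself with the C19 methyl ester. The closest known reaction type is the chelation-controlled SmI2 pinacol cyclisation of β-keto esters with tethered aldehydes, together with SmI2 pinacol closures of medium rings. The ten-membered carbocycle closes by 10-exo-trig addition of the C8 ketyl to C7=O, and the γ-lactone by 5-exo-trig addition–elimination of O7 at C19. C8 should be set by approach of C7 anti to the C9–O bond (Felkin–Anh) and anti to the C17 methyl of the chelate; C7 follows because both oxygens stay on one samarium (cis-diolate), which leaves only the trans ring fusion for the lactone; C17 is funnelled through the chelate of the enolisable β-keto ester (methyl anti to C7). The step needs 1,2-coupling instead of conjugate coupling at C5, vinylogous loss of O4 or O16, or reductive loss of O9; this is secured by the fully substituted C5, by silyl and PMB ethers as poor leaving groups, and by the absence of HMPA and proton sources at low temperature and high dilution.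

Step 24
Reactants: 36 tricyclic lactone
Product: 37 4,9,14-triol lactone
Conditions: HF·pyridine, THF, 0 → 40 °C
Reagents that add atoms: none
Why: Acidic fluoride removes the three secondary silyl ethers and should leave the acetate, the lactone and the PMB ether intact without acyl migration.

Step 25
Reactants: 38 (R)-3-hydroxybutanoic acid
Product: 39 (R)-3-acetoxybutanoic acid
Conditions: Ac2O, pyridine, DMAP (cat.), CH2Cl2, 0 °C → rt; then H2O
Reagents that add atoms: acetic anhydride (CC(=O)OC(C)=O)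
Why: O-acetylation with aqueous hydrolysis of the mixed anhydride; the stereocentre is not involved.

Step 26
Reactants: 37 4,9,14-triol lactone; 39 (R)-3-acetoxybutanoic acid
Product: 40 C4 ester
Conditions: EDC·HCl, DMAP (0.2 equiv), CH2Cl2, −20 → 0 °C
Reagents that add atoms: none
Why: Steglich esterification should be site-selective for the allylic C4–OH (flanked by a CH2), since C14–OH and C9–OH each adjoin a quaternary carbon and C8–OH is tertiary.

Step 27
Reactants: 40 C4 ester
Product: 41 16-O-PMB ether of the target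
Conditions: Ac2O, pyridine, DMAP (cat.), CH2Cl2, 0 °C → rt
Reagents that add atoms: acetic anhydride (CC(=O)OC(C)=O)
Why: Acetylation of the secondary C9 and C14 alcohols; the tertiary C8–OH should not react under these conditions.

Step 28
Reactants: 41 16-O-PMB ether of the target
Product: 42 CNP0316115.1
Conditions: DDQ, CH2Cl2/pH 7 buffer, 0 °C
Reagents that add atoms: none
Why: Oxidative cleavage of the PMB ether under buffered conditions frees the primary allylic C16–OH without ester migration.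

**Compound list**
1 | (S)-(+)-carvone, (5S)-2-methyl-5-(prop-1-en-2-yl)cyclohex-2-en-1-one | CC1=CC[C@@H](CC1=O)C(C)=C | starting material
2 | trimethylsilyl dienol ether of 1 (C10(OSiMe3)=C1, C11=C12) | C[Si](C)(C)OC1=C[C@@H](C(C)=C)CC=C1C | intermediate
3 | 1β-(dimethoxymethyl)-14α-isopropenyl-11-methylcyclohex-11-en-10-one (1α-H) | COC(OC)[C@H]1C(=O)C(C)=CC[C@@H]1C(C)=C | intermediate
4 | potassium enolate of 3 (C10(OK)=C1) | [K+].[O-]C1=C(C(OC)OC)[C@@H](C(C)=C)CC=C1C | intermediate
5 | 1α-(dimethoxymethyl)-14α-isopropenyl-1β,11-dimethylcyclohex-11-en-10-one | COC(OC)[C@]1(C)C(=O)C(C)=CC[C@@H]1C(C)=C | intermediate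
6 | α-methoxy hydroperoxide of 5, 14α-C(CH3)(OCH3)OOH (both epimers at the peroxy carbon) | COC(OC)[C@]1(C)C(=O)C(C)=CC[C@@H]1C(C)(OC)OO | intermediate
7 | peroxyacetate of 6, 14α-C(CH3)(OCH3)OOAc | COC(OC)[C@]1(C)C(=O)C(C)=CC[C@@H]1C(C)(OC)OOC(C)=O | intermediate
8 | 14α-acetoxy-1α-(dimethoxymethyl)-1β,11-dimethylcyclohex-11-en-10-one | COC(OC)[C@]1(C)C(=O)C(C)=CC[C@@H]1OC(C)=O | intermediate
9 | 14α-hydroxy-1α-(dimethoxymethyl)-1β,11-dimethylcyclohex-11-en-10-one | COC(OC)[C@]1(C)C(=O)C(C)=CC[C@@H]1O | intermediate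
10 | 14α-(tert-butyldimethylsilyloxy)-1α-(dimethoxymethyl)-1β,11-dimethylcyclohex-11-en-10-one | COC(OC)[C@]1(C)C(=O)C(C)=CC[C@@H]1O[Si](C)(C)C(C)(C)C | intermediate
11 | 11β,12β-epoxide of 10 (cyclohexan-10-one) | COC(OC)[C@]1(C)C(=O)[C@@]2(C)O[C@H]2C[C@@H]1O[Si](C)(C)C(C)(C)C | intermediate
12 | 14α-(tert-butyldimethylsilyloxy)-1α-(dimethoxymethyl)-1β,11-dimethylcyclohex-10-en-12β-ol | COC(OC)[C@]1(C)C=C(C)[C@@H](O)C[C@@H]1O[Si](C)(C)C(C)(C)C | intermediate
13 | tert-butyl 2-(12β-yloxy)acetate ether of 12 | COC(OC)[C@]1(C)C=C(C)[C@@H](OCC(=O)OC(C)(C)C)C[C@@H]1O[Si](C)(C)C(C)(C)C | intermediate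
14 | lithium ester enolate of 13 | COC(OC)[C@]1(C)C=C(C)[C@@H](OC=C(O[Li])OC(C)(C)C)C[C@@H]1O[Si](C)(C)C(C)(C)C | intermediate
15 | tert-butyl (9R)-hydroxy ester: ring A (C11=C12, 14α-OTBS, 1α-CH(OMe)2, 1β-CH3) bearing 10β-CH(OH)CO2t-Bu, 10α-H | COC(OC)[C@@]1(C)[C@@H](O[Si](C)(C)C(C)(C)C)CC=C(C)[C@@H]1[C@@H](O)C(=O)OC(C)(C)C | intermediate
16 | 9-O-TBS ether of 15 | COC(OC)[C@@]1(C)[C@@H](O[Si](C)(C)C(C)(C)C)CC=C(C)[C@@H]1[C@@H](O[Si](C)(C)C(C)(C)C)C(=O)OC(C)(C)C | intermediate
17 | C2 aldehyde (1α-CHO, 1β-CH3) from 16 | O=C[C@@]1(C)[C@@H](O[Si](C)(C)C(C)(C)C)CC=C(C)[C@@H]1[C@@H](O[Si](C)(C)C(C)(C)C)C(=O)OC(C)(C)C | intermediate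
18 | but-2-yne-1,4-diol | OCC#CCO | starting material
19 | 4-[(4-methoxybenzyl)oxy]but-2-yn-1-ol | OCC#CCOCc1ccc(OC)cc1 | intermediate
20 | sodium cyclic alkoxy(alkenyl)alanate from 19 (Al on C5, O7–Al ring) | [Na+].COCCO[Al-]1(OCCOC)OC/C=C\1COCc2ccc(OC)cc2 | intermediate
21 | (Z)-3-iodo-4-[(4-methoxybenzyl)oxy]but-2-en-1-ol | OC/C=C(\I)COCc1ccc(OC)cc1 | intermediate
22 | TBS ether of 21 | CC(C)(C)[Si](C)(C)OC/C=C(\I)COCc1ccc(OC)cc1 | intermediate
23 | (Z)-2-ethoxydiene from 22 (C(OEt)=CH2 in place of I) | C=C(OCC)/C(COCc1ccc(OC)cc1)=C\CO[Si](C)(C)C(C)(C)C | intermediate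
24 | (Z)-5-(tert-butyldimethylsilyloxy)-3-{[(4-methoxybenzyl)oxy]methyl}pent-3-en-2-one | CC(=O)/C(COCc1ccc(OC)cc1)=C\CO[Si](C)(C)C(C)(C)C | intermediate
25 | diisopinocampheylboron enolate of 24 (from (−)-Ipc2BCl) | C=C(OB([C@@H]1C[C@@H]2C[C@H]([C@H]1C)C2(C)C)[C@@H]1C[C@@H]2C[C@H]([C@H]1C)C2(C)C)/C(COCc1ccc(OC)cc1)=C\CO[Si](C)(C)C(C)(C)C | intermediate
26 | (2R,5Z)-aldol: C2–OH, C4 ketone, O7-TBS, O16-PMB, 9,14-bis-OTBS, C8 tert-butyl ester | CC(C)(C)[Si](C)(C)OC/C=C(/COCc1ccc(OC)cc1)C(=O)C[C@@H](O)[C@@]1(C)[C@@H](O[Si](C)(C)C(C)(C)C)CC=C(C)[C@@H]1[C@@H](O[Si](C)(C)C(C)(C)C)C(=O)OC(C)(C)C | intermediate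
27 | (2R,4R,5Z)-2-acetate 4-alcohol | CC(C)(C)[Si](C)(C)OC/C=C(/COCc1ccc(OC)cc1)[C@H](O)C[C@@H](OC(C)=O)[C@@]1(C)[C@@H](O[Si](C)(C)C(C)(C)C)CC=C(C)[C@@H]1[C@@H](O[Si](C)(C)C(C)(C)C)C(=O)OC(C)(C)C | intermediate
28 | 4-O-TBS ether of 27 | CC(C)(C)[Si](C)(C)OC/C=C(/COCc1ccc(OC)cc1)[C@H](O[Si](C)(C)C(C)(C)C)C[C@@H](OC(C)=O)[C@@]1(C)[C@@H](O[Si](C)(C)C(C)(C)C)CC=C(C)[C@@H]1[C@@H](O[Si](C)(C)C(C)(C)C)C(=O)OC(C)(C)C | intermediate
29 | C8 trimethylsilyl ester | CC(C)(C)[Si](C)(C)OC/C=C(/COCc1ccc(OC)cc1)[C@H](O[Si](C)(C)C(C)(C)C)C[C@@H](OC(C)=O)[C@@]1(C)[C@@H](O[Si](C)(C)C(C)(C)C)CC=C(C)[C@@H]1[C@@H](O[Si](C)(C)C(C)(C)C)C(=O)O[Si](C)(C)C | intermediate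
30 | C8 carboxylic acid | CC(C)(C)[Si](C)(C)OC/C=C(/COCc1ccc(OC)cc1)[C@H](O[Si](C)(C)C(C)(C)C)C[C@@H](OC(C)=O)[C@@]1(C)[C@@H](O[Si](C)(C)C(C)(C)C)CC=C(C)[C@@H]1[C@@H](O[Si](C)(C)C(C)(C)C)C(=O)O | intermediate
31 | C8 acyl imidazolide | CC(C)(C)[Si](C)(C)OC/C=C(/COCc1ccc(OC)cc1)[C@H](O[Si](C)(C)C(C)(C)C)C[C@@H](OC(C)=O)[C@@]1(C)[C@@H](O[Si](C)(C)C(C)(C)C)CC=C(C)[C@@H]1[C@@H](O[Si](C)(C)C(C)(C)C)C(=O)n1ccnc1 | intermediate
32 | methyl β-keto ester (C8 ketone, C17 methyl, C19 ester; C17 epimers) | CC(C)(C)[Si](C)(C)OC/C=C(/COCc1ccc(OC)cc1)[C@H](O[Si](C)(C)C(C)(C)C)C[C@@H](OC(C)=O)[C@@]1(C)[C@@H](O[Si](C)(C)C(C)(C)C)CC=C(C)[C@@H]1[C@@H](O[Si](C)(C)C(C)(C)C)C(=O)C(C)C(=O)OC | intermediate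
33 | C7 primary allylic alcohol of 32 | OC/C=C(/COCc1ccc(OC)cc1)[C@H](O[Si](C)(C)C(C)(C)C)C[C@@H](OC(C)=O)[C@@]1(C)[C@@H](O[Si](C)(C)C(C)(C)C)CC=C(C)[C@@H]1[C@@H](O[Si](C)(C)C(C)(C)C)C(=O)C(C)C(=O)OC | intermediate
34 | seco keto aldehyde: (2R,4R,5Z,9R) C7 enal, C8 ketone, C19 methyl ester | O=C/C=C(/COCc1ccc(OC)cc1)[C@H](O[Si](C)(C)C(C)(C)C)C[C@@H](OC(C)=O)[C@@]1(C)[C@@H](O[Si](C)(C)C(C)(C)C)CC=C(C)[C@@H]1[C@@H](O[Si](C)(C)C(C)(C)C)C(=O)C(C)C(=O)OC | intermediate
35 | ten-membered (7S,8S)-7,8-diol methyl ester (17R), before lactonisation | CC(C)(C)[Si](C)(C)O[C@@H]1C[C@@H](OC(C)=O)[C@@]2(C)[C@@H](O[Si](C)(C)C(C)(C)C)CC=C(C)[C@@H]2[C@@H](O[Si](C)(C)C(C)(C)C)[C@](O)([C@@H](C)C(=O)OC)[C@@H](O)/C=C\1COCc3ccc(OC)cc3 | intermediate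
36 | tricyclic lactone: 2-OAc, 4,9,14-tris-OTBS, 16-OPMB, 8-OH, (7S,8S,17R) as in 42 | CC(C)(C)[Si](C)(C)O[C@@H]1C[C@@H](OC(C)=O)[C@@]2(C)[C@@H](O[Si](C)(C)C(C)(C)C)CC=C(C)[C@@H]2[C@@H](O[Si](C)(C)C(C)(C)C)[C@@]3(O)[C@H](/C=C\1COCc4ccc(OC)cc4)OC(=O)[C@@H]3C | intermediate
37 | 4,9,14-triol lactone (2-OAc, 16-OPMB, 8-OH) | O[C@@H]1C[C@@H](OC(C)=O)[C@@]2(C)[C@@H](O)CC=C(C)[C@@H]2[C@@H](O)[C@@]3(O)[C@H](/C=C\1COCc4ccc(OC)cc4)OC(=O)[C@@H]3C | intermediate
38 | (R)-3-hydroxybutanoic acid | C[C@@H](O)CC(=O)O | starting material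
39 | (R)-3-acetoxybutanoic acid | CC(=O)O[C@H](C)CC(=O)O | intermediate
40 | 4-O-[(R)-3-acetoxybutanoyl] 9,14-diol | CC(=O)O[C@H](C)CC(=O)O[C@@H]1C[C@@H](OC(C)=O)[C@@]2(C)[C@@H](O)CC=C(C)[C@@H]2[C@@H](O)[C@@]3(O)[C@H](/C=C\1COCc4ccc(OC)cc4)OC(=O)[C@@H]3C | intermediate
41 | 16-O-(4-methoxybenzyl) ether of 42 | CC(=O)O[C@H](C)CC(=O)O[C@@H]1C[C@@H](OC(C)=O)[C@@]2(C)[C@@H](OC(C)=O)CC=C(C)[C@@H]2[C@@H](OC(C)=O)[C@@]3(O)[C@H](/C=C\1COCc4ccc(OC)cc4)OC(=O)[C@@H]3C | intermediate
42 | CNP0316115.1 | CC(=O)O[C@H](C)CC(=O)O[C@@H]1C[C@@H](OC(C)=O)[C@@]2(C)[C@@H](OC(C)=O)CC=C(C)[C@@H]2[C@@H](OC(C)=O)[C@@]2(O)[C@H](/C=C\1CO)OC(=O)[C@@H]2C | target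

**Totals**
Total step count: 28. Longest linear sequence: 23 steps (steps 1–11, 16–24, 26–28).

**Steps most likely to fail**

Step 23. Electron transfer to the enal may outrun C7–C8 coupling, giving conjugate coupling at C5, vinylogous loss of O4 or O16, plain carbonyl reduction, loss of the (5Z) geometry through the delocalised ketyl, or poor facial selectivity at C7/C8.

Step 9. The hindered enolate may undergo a [1,2]-shift or elimination instead of the [2,3]-shift, or the rearrangement may give the wrong C9 configuration. The fallback separates C–C bond formation from oxygenation and sets out from 12. Acetylation (Ac2O, pyridine) would give the allylic acetate F1. Ireland–Claisen rearrangement (LiN(i-Pr)2, TBSCl, THF/HMPA, −78 → 60 °C, acidic work-up) would transfer chirality suprafacially to give the 10β-acetic acid F2. This would be converted (Boc2O, DMAP, t-BuOH) into the tert-butyl ester F3. Hydroxylation of its potassium enolate (KN(SiMe3)2, then (+)-(camphorsulfonyl)oxaziridine, with the antipode tried if the reagent and substrate prove mismatched) would give the (9R)-alcohol and come back to the route at 15.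

Step 16. Facial selectivity at C2 may be poor if the reagent and the α-quaternary aldehyde are mismatched, and addition to the neopentyl aldehyde may be slow. The fallback uses an auxiliary-controlled acetate aldol and sets out from 17. A Nagao aldol with (S)-3-acetyl-4-isopropyl-1,3-thiazolidine-2-thione (Sn(OTf)2, N-ethylpiperidine, CH2Cl2, −78 °C) would give the (2R)-β-hydroxy imide F4. Displacement of the auxiliary (MeNHOMe·HCl, imidazole, CH2Cl2) would give the Weinreb amide F5. Addition of the (Z)-alkenyllithium F6, made from 22 with t-BuLi in Et2O at −78 °C and used in excess, would give the β-hydroxy enone and come back to the route at 26.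

**Further compounds**
F1 | step 9 | 12β-acetate of 12 | COC(OC)[C@]1(C)C=C(C)[C@@H](OC(C)=O)C[C@@H]1O[Si](C)(C)C(C)(C)C
F2 | step 9 | 10β-(carboxymethyl) ring A acid (C11=C12) | COC(OC)[C@@]1(C)[C@@H](O[Si](C)(C)C(C)(C)C)CC=C(C)[C@@H]1CC(=O)O
F3 | step 9 | tert-butyl ester of F2 | COC(OC)[C@@]1(C)[C@@H](O[Si](C)(C)C(C)(C)C)CC=C(C)[C@@H]1CC(=O)OC(C)(C)C
F4 | step 16 | (2R)-β-hydroxy N-acyl (S)-4-isopropylthiazolidine-2-thione | S=C1SC[C@H](C(C)C)N1C(=O)C[C@@H](O)[C@@]1(C)[C@@H](O[Si](C)(C)C(C)(C)C)CC=C(C)[C@@H]1[C@@H](O[Si](C)(C)C(C)(C)C)C(=O)OC(C)(C)C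
F5 | step 16 | (2R)-β-hydroxy Weinreb amide | CON(C)C(=O)C[C@@H](O)[C@@]1(C)[C@@H](O[Si](C)(C)C(C)(C)C)CC=C(C)[C@@H]1[C@@H](O[Si](C)(C)C(C)(C)C)C(=O)OC(C)(C)C
F6 | step 16 | (Z)-alkenyllithium from 22 | CC(C)(C)[Si](C)(C)OC/C=C(\[Li])COCc1ccc(OC)cc1
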